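**Strategy.** The route rests on recognising ring A (C3a–C4–C5–C6–C7–C7a), cis-fused along C6–C7 to the cyclobutane C6–C7–C3'–C8', with oxidised C3' on C7 and the butenolide carbon C7a next to it, as the adduct of cyclobut-2-enone and a 1-oxygenated butadiene. One catalytic enantioselective Diels–Alder reaction forms C5–C6 and C7–C7a, closes ring A and fixes C6 and C7 absolutely; every later stereocentre is relayed from this cis-fused bicycle. The precursors are cyclobutenone and (E)-1-(triisopropylsilyloxy)buta-1,3-diene. The cyclobutanone carbonyl then carries the propyl and spiro-phthalide units, and the C7a silyl ether becomes the ketone on which the butylidene butenolide is built.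

Key step: step 4

Remarks on the chemistry:
- Locants. Positions are discussed with the phthalide numbering: unit A = C1, O2, C3, C3a, C4–C7, C7a, butylidene C8; unit B = C1', O2', spiro C3', propyl-bearing C8'. In the bicyclo[4.2.0]octane names of the intermediates C1 = C6, C2 = C5, C3 = C4, C4 = C3a, C5 = C7a, C6 = C7, C7 = C3', C8 = C8'. The ketone therefore takes the lower locant (7-one); numbered from the other bridgehead the adduct 6 is the 2-silyloxy-oct-3-en-8-one.
- The target is (6S,7R,3'R,8'R). On the cyclobutane, C5, C7a, the propyl group and O2' lie on one face (concave); H6, H7, H8' and the aryl carbon lie on the other (convex).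
- Assumption: the (S)-configured oxazaborolidine–AlBr3 catalyst is taken to expose the face of cyclobutenone that leads to (1S,5S,6R)-6, by analogy with other 2-cycloalkenones. Should the sense prove opposite, the (R)-antipode, equally available from (R)-diphenylprolinol, is used and nothing else changes.

**Route**

Step 1
Reactants: 1 3-oxocyclobutane-1-carboxylic acid
Product: 2 3-bromocyclobutan-1-one
Conditions: HgO, Br2, MgSO4, CH2Cl2, reflux
Reagents that add atoms: bromine, BrBr
Why: Cristol–Firth variant of the Hunsdiecker bromodecarboxylation, in which the acyl hypobromite fragments by a radical chain to the secondary bromide; no stereocentre is involved.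

Step 2
Reactants: 2 3-bromocyclobutan-1-one
Product: 3 cyclobut-2-en-1-one
Conditions: n-Bu3N, neat, rt, reduced pressure, product collected at −78 °C and used as a cold CH2Cl2 solution
Reagents that add atoms: none
Why: E1cB dehydrobromination of a β-bromo ketone by a tertiary amine, the volatile enone being removed as it forms so that its polymerisation is limited.

Step 3
Reactants: 4 (E)-but-2-enal
Product: 5 (E)-1-(triisopropylsilyloxy)buta-1,3-diene
Conditions: TIPSOTf, Et3N, Et2O, 0 °C → rt
Reagents that add atoms: triisopropylsilyl trifluoromethanesulfonate, CC(C)[Si](C(C)C)(C(C)C)OS(=O)(=O)C(F)(F)F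
Why: Vinylogous soft enolisation (O-silylation of the aldehyde, then γ-deprotonation by the amine) should give the silyl dienol ether mainly as the E isomer, the only geometry that reacts readily in the cycloaddition.

Step 4
Reactants: 3 cyclobut-2-en-1-one; 5 (E)-1-(triisopropylsilyloxy)buta-1,3-diene
Product: 6 (1S,5S,6R)-5-(triisopropylsilyloxy)bicyclo[4.2.0]oct-3-en-7-one (H1, H5 and H6 all cis; silyloxy group cis to the carbonyl carbon)
Conditions: (S)-3,3-diphenyl-1-(o-tolyl)tetrahydro-1H,3H-pyrrolo[1,2-c][1,3,2]oxazaborole (10 mol %), AlBr3 (8 mol %), 5 in excess, CH2Cl2, −78 °C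
Reagents that add atoms: none
Why: The AlBr3-activated oxazaborolidine binds the carbonyl oxygen of 3 and lowers its LUMO, so that diene 5 adds in a concerted, asynchronous endo [4+2] cycloaddition in which C5, the nucleophilic terminus, bonds to the β-carbon C6 ahead of the oxygen-bearing terminus C7a bonding to the α-carbon C7. The closest known reaction types are the Lewis-acid-promoted Diels–Alder reaction of cyclobutenone and the oxazaborolidinium-catalysed enantioselective Diels–Alder reaction of 2-cycloalkenones with silyloxydienes. Ring A is closed in this single intermolecular cycloaddition, both sigma bonds forming suprafacially on diene and dienophile. C6 and C7 are cis because the dienophile double bond is locked cis in the four-membered ring, and their absolute configuration is set by the chiral Lewis acid, which shields one face of the coordinated enone; C7a is set by the E geometry of 5 together with the endo orientation of the ring carbonyl, which leaves the silyloxy group cis to C3'. The step needs ortho regioselectivity (C7a on C7), endo selectivity and face selectivity, which are secured by the 1-silyloxy donor of 5, by the compact ring carbonyl under the diene, and by the catalyst. Release of ring strain allows reaction at −78 °C, where the acid-sensitive silyl dienol ether should survive.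

Step 5
Reactants: 6 (1S,5S,6R)-5-(triisopropylsilyloxy)bicyclo[4.2.0]oct-3-en-7-one; 7 propanal
Product: 9 8-(1-hydroxypropyl)-5-(triisopropylsilyloxy)bicyclo[4.2.0]oct-3-en-7-one (epimers at C8 and at the carbinol carbon; ring centres as in 6), via lithium cyclobutenolate 8 (not isolated)
Conditions: LiN(i-Pr)2, THF, −78 °C; propanal, −78 °C; AcOH quench
Reagents that add atoms: none
Why: Directed aldol addition, in which the hindered amide should deprotonate kinetically at the C8' methylene and not at the ring-fusion methine C7; the two new centres disappear in steps 6 and 7, so their configuration is immaterial.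

Step 6
Reactants: 9 8-(1-hydroxypropyl)-5-(triisopropylsilyloxy)bicyclo[4.2.0]oct-3-en-7-one
Product: 11 (E)-8-propylidene-5-(triisopropylsilyloxy)bicyclo[4.2.0]oct-3-en-7-one (ring centres as in 6), via secondary mesylate 10 (not isolated)
Conditions: MsCl, Et3N, CH2Cl2, 0 °C; then DBU, rt
Reagents that add atoms: none
Why: Mesylation followed by E1cB elimination completes the aldol condensation under mild conditions and should give the conjugated exocyclic enone, the E geometry being expected but of no consequence.

Step 7
Reactants: 11 (E)-8-propylidene-5-(triisopropylsilyloxy)bicyclo[4.2.0]oct-3-en-7-one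
Product: 12 8-propyl-5-(triisopropylsilyloxy)bicyclo[4.2.0]octan-7-one (propyl on the concave face, cis to C2; H1, H6 and H8 on one face of the four-membered ring)
Conditions: H2 (1 atm), Pd on carbon (10 wt %), EtOAc, rt; used without exposure to base
Reagents that add atoms: none
Why: Heterogeneous catalytic hydrogenation should deliver hydrogen to the exocyclic alkene from the convex face of the cis-fused bicycle (the face of H6 and H7), which places the C8' propyl group on the concave face cis to C5, while the isolated ring A alkene is saturated in the same operation.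

Step 8
Reactants: 12 8-propyl-5-(triisopropylsilyloxy)bicyclo[4.2.0]octan-7-one; 13 methyl 2-iodobenzoate
Product: 16 8-propyl-5-(triisopropylsilyloxy)-3'H-spiro[bicyclo[4.2.0]octane-7,1'-[2]benzofuran]-3'-one (lactone oxygen cis to propyl and to C5; aryl carbon on the convex face), via [2-(methoxycarbonyl)phenyl]magnesium chloride 14 (not isolated), via chloromagnesium tertiary alkoxide 15 (not isolated)
Conditions: 13, i-PrMgCl·LiCl, THF, −40 °C; then 12, LaCl3·2LiCl, −40 °C → rt; aq NH4Cl
Reagents that add atoms: none
Why: Iodine–magnesium exchange gives a functionalised aryl Grignard reagent that should add to the strained cyclobutanone from the convex face, anti to the C8' propyl group and to ring A, so that the new C3'–O bond lies cis to propyl and C7a, and the alkoxide then closes the phthalide on the neighbouring ester (addition–lactonisation), LaCl3·2LiCl suppressing enolisation.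

Step 9
Reactants: 16 8-propyl-5-(triisopropylsilyloxy)-3'H-spiro[bicyclo[4.2.0]octane-7,1'-[2]benzofuran]-3'-one
Product: 17 5-hydroxy-8-propyl-3'H-spiro[bicyclo[4.2.0]octane-7,1'-[2]benzofuran]-3'-one (stereocentres as in 16)
Conditions: Bu4NF, AcOH, THF, rt
Reagents that add atoms: none
Why: Fluoride-mediated silyl ether cleavage, buffered with acetic acid so that no basic alkoxide is exposed to the lactone.

Step 10
Reactants: 17 5-hydroxy-8-propyl-3'H-spiro[bicyclo[4.2.0]octane-7,1'-[2]benzofuran]-3'-one
Product: 18 8-propyl-3'H-spiro[bicyclo[4.2.0]octane-7,1'-[2]benzofuran]-3',5-dione (C7a ketone; remaining centres as in 16)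
Conditions: DMP, CH2Cl2, 0 °C → rt
Reagents that add atoms: none
Why: Dess–Martin oxidation of the secondary alcohol under non-basic conditions, which avoids β-elimination of the C3' carboxylate from the new ketone.

Step 11
Reactants: 18 8-propyl-3'H-spiro[bicyclo[4.2.0]octane-7,1'-[2]benzofuran]-3',5-dione; 19 pentanoyl chloride
Product: 21 4-pentanoyl-8-propyl-3'H-spiro[bicyclo[4.2.0]octane-7,1'-[2]benzofuran]-3',5-dione (1,3-diketone present mainly as its enol; C4 undefined), via lithium C3a enolate 20 (not isolated)
Conditions: LiN(SiMe3)2 (2.1 equiv), THF–toluene, −78 °C; pentanoyl chloride, −78 → 0 °C; AcOH quench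
Reagents that add atoms: none
Why: Claisen-type C-acylation of a kinetic lithium enolate by an acid chloride, the hindered amide taking a proton from the C3a methylene and not from the ring-fusion methine C7 (whose enolate could expel the C3' carboxylate), with the second equivalent of base storing the product as its stable diketonate.

Step 12
Reactants: 21 4-pentanoyl-8-propyl-3'H-spiro[bicyclo[4.2.0]octane-7,1'-[2]benzofuran]-3',5-dione
Product: 22 3'-oxo-4-pentanoyl-8-propyl-3'H-spiro[bicyclo[4.2.0]oct-4-ene-7,1'-[2]benzofuran]-5-yl trifluoromethanesulfonate (C7a–OTf, C7a=C3a)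
Conditions: Tf2O, i-Pr2NEt, CH2Cl2, −78 °C
Reagents that add atoms: trifluoromethanesulfonic anhydride, O=S(=O)(OS(=O)(=O)C(F)(F)F)C(F)(F)F
Why: O-Sulfonylation of the 1,3-diketone through its preferred endocyclic enol (ring C7a=C3a, hydrogen-bonded to the side-chain carbonyl), as known for 2-acylcyclohexanones, should give the ring vinyl triflate.

Step 13
Reactants: 22 3'-oxo-4-pentanoyl-8-propyl-3'H-spiro[bicyclo[4.2.0]oct-4-ene-7,1'-[2]benzofuran]-5-yl trifluoromethanesulfonate
Product: 23 CNP0248594.2, the (6S,7R,3'R,8'R) target with the (Z)-butylidene butenolide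
Conditions: Pd(PPh3)4 (5 mol %), CO (1 atm), Et3N, MeCN, 60 °C
Reagents that add atoms: carbon monoxide, [C-]#[O+]
Why: Palladium-catalysed carbonylative enol-lactonisation, in which oxidative addition of zerovalent palladium to the vinyl triflate and CO insertion give an acylpalladium species that the enolate oxygen of the neighbouring pentanoyl ketone captures to close the five-membered ylidenebutenolide, the Z alkene (propyl cis to O2, away from C4) being favoured by allylic strain.

**Compound list**

1 | 3-oxocyclobutane-1-carboxylic acid | O=C1CC(C1)C(=O)O | starting material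
2 | 3-bromocyclobutan-1-one | O=C1CC(Br)C1 | intermediate
3 | cyclobut-2-en-1-one | O=C1C=CC1 | intermediate
4 | (E)-but-2-enal | C/C=C/C=O | starting material
5 | (E)-1-(triisopropylsilyloxy)buta-1,3-diene | C=C/C=C/O[Si](C(C)C)(C(C)C)C(C)C | intermediate
6 | (1S,5S,6R)-5-(triisopropylsilyloxy)bicyclo[4.2.0]oct-3-en-7-one | CC(C)[Si](O[C@H]1C=CC[C@H]2CC(=O)[C@@H]12)(C(C)C)C(C)C | intermediate
7 | propanal | CCC=O | starting material
8 | lithium cyclobutenolate of 6 (C3'–OLi, C3'=C8'; not isolated) | CC(C)[Si](O[C@H]1C=CC[C@H]2C=C(O[Li])[C@@H]12)(C(C)C)C(C)C | intermediate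
9 | 8-(1-hydroxypropyl)-5-(triisopropylsilyloxy)bicyclo[4.2.0]oct-3-en-7-one, ring centres as in 6, epimers at C8 and the carbinol carbon | CC(C)[Si](O[C@H]1C=CC[C@H]2C(C(O)CC)C(=O)[C@@H]12)(C(C)C)C(C)C | intermediate
10 | methanesulfonate of 9 (not isolated) | CC(C)[Si](O[C@H]1C=CC[C@H]2C(C(CC)OS(C)(=O)=O)C(=O)[C@@H]12)(C(C)C)C(C)C | intermediate
11 | (E)-8-propylidene-5-(triisopropylsilyloxy)bicyclo[4.2.0]oct-3-en-7-one, ring centres as in 6 | CC(C)[Si](O[C@H]1C=CC[C@H]2/C(=C\CC)C(=O)[C@@H]12)(C(C)C)C(C)C | intermediate
12 | 8-propyl-5-(triisopropylsilyloxy)bicyclo[4.2.0]octan-7-one, propyl on the concave face cis to C2 | CC(C)[Si](O[C@H]1CCC[C@H]2[C@@H](CCC)C(=O)[C@@H]12)(C(C)C)C(C)C | intermediate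
13 | methyl 2-iodobenzoate | COC(=O)c1ccccc1I | starting material
14 | [2-(methoxycarbonyl)phenyl]magnesium chloride (not isolated) | COC(=O)c1ccccc1[Mg]Cl | intermediate
15 | chloromagnesium alkoxide of the C3' aryl carbinol, aryl on the convex face (not isolated) | CC(C)[Si](O[C@H]1CCC[C@H]2[C@@H](CCC)[C@](O[Mg]Cl)(c3ccccc3C(=O)OC)[C@@H]12)(C(C)C)C(C)C | intermediate
16 | 8-propyl-5-(triisopropylsilyloxy)-3'H-spiro[bicyclo[4.2.0]octane-7,1'-[2]benzofuran]-3'-one, lactone O cis to propyl and C5 | CC(C)[Si](O[C@H]1CCC[C@H]2[C@@H](CCC)[C@@]3(OC(=O)c4ccccc43)[C@@H]12)(C(C)C)C(C)C | intermediate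
17 | 5-hydroxy-8-propyl-3'H-spiro[bicyclo[4.2.0]octane-7,1'-[2]benzofuran]-3'-one | O[C@H]1CCC[C@H]2[C@@H](CCC)[C@@]3(OC(=O)c4ccccc43)[C@@H]12 | intermediate
18 | 8-propyl-3'H-spiro[bicyclo[4.2.0]octane-7,1'-[2]benzofuran]-3',5-dione | O=C1CCC[C@H]2[C@@H](CCC)[C@@]3(OC(=O)c4ccccc43)[C@@H]12 | intermediate
19 | pentanoyl chloride | CCCCC(=O)Cl | starting material
20 | lithium C3a enolate of 18 (not isolated) | [Li]OC1=CCC[C@H]2[C@@H](CCC)[C@@]3(OC(=O)c4ccccc43)[C@@H]12 | intermediate
21 | 4-pentanoyl-8-propyl-3'H-spiro[bicyclo[4.2.0]octane-7,1'-[2]benzofuran]-3',5-dione (diketo form drawn) | O=C1C(C(=O)CCCC)CC[C@H]2[C@@H](CCC)[C@@]3(OC(=O)c4ccccc43)[C@@H]12 | intermediate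
22 | 3'-oxo-4-pentanoyl-8-propyl-3'H-spiro[bicyclo[4.2.0]oct-4-ene-7,1'-[2]benzofuran]-5-yl trifluoromethanesulfonate | FC(F)(F)S(=O)(=O)OC1=C(C(=O)CCCC)CC[C@H]2[C@@H](CCC)[C@@]3(OC(=O)c4ccccc43)[C@@H]12 | intermediate
23 | CNP0248594.2, (6S,7R,3'R,8'R), (Z)-butylidene | CCC/C=C1\OC(=O)C2=C1CC[C@H]1[C@@H](CCC)[C@@]3(OC(=O)c4ccccc43)[C@@H]21 | target

**Totals**

Total step count: 13. Longest linear sequence: 12 steps (steps 1, 2 and 4 to 13, from 3-oxocyclobutane-1-carboxylic acid).

**Steps most likely to fail**

1. Step 4. The strongly Lewis acidic catalyst may degrade the silyl dienol ether (desilylation or Mukaiyama–Michael-type addition in place of cycloaddition), or face discrimination on so small a dienophile may be insufficient. The fallback sets out from 3 and 5 and comes back at 6. The cycloaddition is run without a chiral catalyst (ZnCl2 in CH2Cl2 at low temperature, or simply at rt), which should give the same ortho, endo adduct as the racemate, that is 6 together with its mirror image (1R,5R,6S)-5-(triisopropylsilyloxy)bicyclo[4.2.0]oct-3-en-7-one F1. The enantiomers are then separated by preparative chromatography on a chiral stationary phase (amylose tris(3,5-dimethylphenylcarbamate), supercritical CO2/i-PrOH), and the route continues with 6.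

2. Step 8. Enolisation of the hindered, α-branched cyclobutanone by the basic arylmagnesium reagent may compete with addition, returning ketone and eroding the contra-thermodynamic C8' configuration. The fallback sets out from 12 and comes back at 16. (2-Bromophenyl)methanol is treated with two equivalents of n-BuLi (THF, −78 °C) to give lithium (2-lithiophenyl)methanolate F2, which is transmetallated with CeCl3 and added to 12. The less basic organocerium reagent should add from the same convex face to give the diol 7-[2-(hydroxymethyl)phenyl]-8-propyl-5-(triisopropylsilyloxy)bicyclo[4.2.0]octan-7-ol F3. Oxidative lactonisation with catalytic TEMPO and PhI(OAc)2 (primary alcohol to aldehyde, lactol, then lactone) returns the route to 16.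

3. Step 12. Sulfonylation may take place at the side-chain oxygen instead of the ring oxygen, or give a mixture of regioisomeric enol triflates, which would misplace the carbonylation site. The fallback sets out from 18 and comes back at 23, fixing the regiochemistry by the order of bond formation:
   - Vilsmeier–Haack–Arnold bromoformylation of 18 (PBr3, DMF, CHCl3, then aq NaOAc) puts bromine on the former carbonyl carbon C7a and the formyl group on C3a, giving 5-bromo-3'-oxo-8-propyl-3'H-spiro[bicyclo[4.2.0]oct-4-ene-7,1'-[2]benzofuran]-4-carbaldehyde F4.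
   - n-BuMgCl (THF, −78 °C) adds to the aldehyde in preference to the lactone to give 5-bromo-4-(1-hydroxypentyl)-8-propyl-3'H-spiro[bicyclo[4.2.0]oct-4-ene-7,1'-[2]benzofuran]-3'-one F5.
   - DMP oxidation gives 5-bromo-4-pentanoyl-8-propyl-3'H-spiro[bicyclo[4.2.0]oct-4-ene-7,1'-[2]benzofuran]-3'-one F6.
   - The carbonylative lactonisation of step 13 (Pd(PPh3)4, CO, Et3N, MeCN, 60 °C), applied to this β-bromo enone, closes the butenolide and delivers 23.

**Further compounds**

F1 | step 4 | (1R,5R,6S)-5-(triisopropylsilyloxy)bicyclo[4.2.0]oct-3-en-7-one | CC(C)[Si](O[C@@H]1C=CC[C@@H]2CC(=O)[C@H]12)(C(C)C)C(C)C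
F2 | step 8 | lithium (2-lithiophenyl)methanolate | [Li]OCc1ccccc1[Li]
F3 | step 8 | 7-[2-(hydroxymethyl)phenyl]-8-propyl-5-(triisopropylsilyloxy)bicyclo[4.2.0]octan-7-ol, aryl on the convex face | CC(C)[Si](O[C@H]1CCC[C@H]2[C@@H](CCC)[C@](O)(c3ccccc3CO)[C@@H]12)(C(C)C)C(C)C
F4 | step 12 | 5-bromo-3'-oxo-8-propyl-3'H-spiro[bicyclo[4.2.0]oct-4-ene-7,1'-[2]benzofuran]-4-carbaldehyde | BrC1=C(C=O)CC[C@H]2[C@@H](CCC)[C@@]3(OC(=O)c4ccccc43)[C@@H]12
F5 | step 12 | 5-bromo-4-(1-hydroxypentyl)-8-propyl-3'H-spiro[bicyclo[4.2.0]oct-4-ene-7,1'-[2]benzofuran]-3'-one, carbinol epimers | BrC1=C(C(O)CCCC)CC[C@H]2[C@@H](CCC)[C@@]3(OC(=O)c4ccccc43)[C@@H]12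
F6 | step 12 | 5-bromo-4-pentanoyl-8-propyl-3'H-spiro[bicyclo[4.2.0]oct-4-ene-7,1'-[2]benzofuran]-3'-one | BrC1=C(C(=O)CCCC)CC[C@H]2[C@@H](CCC)[C@@]3(OC(=O)c4ccccc43)[C@@H]12
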